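**Plan**

- Retrosynthesis: the nineteen O–CH3 bonds are cut first; ring A is then opened at the bond joining its positions 1 and 6 and the bond joining its positions 2 and 3 (a carboxyl group on position 2 is lost), which leaves a 3-aryloxypropiolate on the ring B oxygen and a 1,1-dimethoxy-3-silyloxybutadiene.
- Enabling feature: ring A is a 5-aryloxyresorcinol whose ether carbon (position 1) is meta to the two hydroxyl carbons (positions 3 and 5); a 1,1,3-trioxygenated diene (positions 3 to 6) and an oxygen-substituted ynoate (positions 1 and 2) give exactly this 1,3,5 oxygen pattern on cycloaddition and aromatisation.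
- The heptamer of rings B to H is cut at the three ethers running from position 4 of rings C, E and G to position 1 of rings D, F and H, into the ring H phenol and three copies of one bromo aldehyde dimer; the inner ether of that dimer (position 2 of ring B, D or F to position 1 of ring C, E or G) is cut last.
- Forward: the dimer is made (steps 1, 2); ring H plus dimer gives rings F to H, Baeyer–Villiger oxidation turns the aldehyde into the next phenol, and two repeats add rings E, D and then C, B (steps 3 to 8). Since every coupling needs an aryl bromide that would not survive organolithium chemistry, ring A is built last on the free ring B hydroxyl (steps 9 to 13), followed by decarboxylation (step 14) and global demethylation (step 15).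
- Stereochemistry: the target has no stereocentre or stereoaxis, so only regio- and chemoselectivity need control.

Key step: step 13

Remark: rings are lettered A to H from the 3,5-dihydroxyphenoxy end; in each ring position 1 is the carbon whose ether oxygen points towards ring A (in ring A, its own ether carbon) and the second ether carbon takes the lower of its two possible numbers; the three aromatic starting materials of steps 1 to 3 are taken to be catalogue compounds.

**Route**

Step 1
Reactants: 1 5-bromo-1,2,3-trimethoxybenzene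
Product: 3 6-bromo-2,3,4-trimethoxybenzaldehyde, via chloro ether 2 (not isolated)
Conditions: Cl2CHOMe, TiCl4, CH2Cl2, 0 °C; then ice-water
Reagents that add atoms: dichloromethyl methyl ether, ClC(Cl)OC; water, O
Why: Rieche formylation (a Friedel–Crafts reaction of the TiCl4-activated dichloromethyl ether) can enter only the two equivalent free positions of 1, each ortho and para to methoxy groups, and hydrolysis of chloro ether 2 on work-up should release the aldehyde.

Step 2
Reactants: 3 6-bromo-2,3,4-trimethoxybenzaldehyde; 4 4-bromo-2,6-dimethoxyphenol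
Product: 5 dimer aldehyde (6-(4-bromo-2,6-dimethoxyphenoxy)-2,3,4-trimethoxybenzaldehyde)
Conditions: CuI (10 mol %), picolinic acid (20 mol %), K3PO4, DMSO, 80 °C, argon; 3 in slight excess
Reagents that add atoms: none
Why: Ullmann diaryl ether coupling under catalysis by monovalent copper should engage only the bromide of 3, which is activated by the ortho formyl group, while the bromide of 4 sits para to a phenoxide oxygen on an electron-rich ring and should remain; this makes, at the monomer stage, the crowded ether that later links position 2 of rings B, D and F to position 1 of rings C, E and G.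

Step 3
Reactants: 5 dimer aldehyde; 6 2,4,6-trimethoxyphenol
Product: 7 trimer aldehyde (rings F G H)
Conditions: CuI (20 mol %), picolinic acid (40 mol %), K3PO4, DMSO, 100 °C, argon; 6 in excess
Reagents that add atoms: none
Why: Ullmann coupling of a 2,6-disubstituted phenoxide with an unhindered aryl bromide, the polarity in which polymethoxylated diaryl ethers are classically made, should form the ether between position 4 of ring G and position 1 of ring H while the distant aldehyde stays untouched.

Step 4
Reactants: 7 trimer aldehyde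
Product: 9 trimer phenol (free hydroxyl on position 1 of ring F), via trimer formate 8 (not isolated)
Conditions: mCPBA, CH2Cl2, 0 °C to rt; aq. Na2SO3 wash; then Et3N (cat.), MeOH, rt
Reagents that add atoms: mCPBA (3-chloroperoxybenzoic acid), OOC(=O)c1cccc(Cl)c1
Why: Baeyer–Villiger oxidation should proceed with migration of the electron-rich, doubly ortho-oxygenated aryl group in preference to hydride, and amine-catalysed methanolysis of the aryl formate then frees the phenol after the peracid has been removed.

Step 5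
Reactants: 9 trimer phenol; 5 dimer aldehyde
Product: 10 pentamer aldehyde (rings D to H)
Conditions: CuI (20 mol %), picolinic acid (40 mol %), K3PO4, DMSO, 100 °C, argon; 5 in excess
Reagents that add atoms: none
Why: Ullmann coupling in the same polarity as step 3 (hindered phenoxide, unhindered aryl bromide) should form the ether between position 4 of ring E and position 1 of ring F.

Step 6
Reactants: 10 pentamer aldehyde
Product: 12 pentamer phenol (free hydroxyl on position 1 of ring D), via pentamer formate 11 (not isolated)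
Conditions: mCPBA, CH2Cl2, 0 °C to rt; aq. Na2SO3 wash; then Et3N (cat.), MeOH, rt
Reagents that add atoms: mCPBA (3-chloroperoxybenzoic acid), OOC(=O)c1cccc(Cl)c1
Why: Baeyer–Villiger oxidation with aryl migration followed by methanolysis of the formate, as in step 4, should unmask the hydroxyl on position 1 of ring D.

Step 7
Reactants: 12 pentamer phenol; 5 dimer aldehyde
Product: 13 heptamer aldehyde (rings B to H)
Conditions: CuI (20 mol %), picolinic acid (40 mol %), K3PO4, DMSO, 100 °C, argon; 5 in excess
Reagents that add atoms: none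
Why: Ullmann coupling in the same polarity as steps 3 and 5 should form the ether between position 4 of ring C and position 1 of ring D and so complete the chain of rings B to H.

Step 8
Reactants: 13 heptamer aldehyde
Product: 15 heptamer phenol (free hydroxyl on position 1 of ring B), via heptamer formate 14 (not isolated)
Conditions: mCPBA, CH2Cl2, 0 °C to rt; aq. Na2SO3 wash; then Et3N (cat.), MeOH, rt
Reagents that add atoms: mCPBA (3-chloroperoxybenzoic acid), OOC(=O)c1cccc(Cl)c1
Why: Baeyer–Villiger oxidation with aryl migration followed by methanolysis of the formate should turn the formyl carbon into the ring B oxygen on which ring A is built.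

Step 9
Reactants: 15 heptamer phenol; 16 trichloroethylene
Product: 17 heptamer (E)-1,2-dichlorovinyl ether
Conditions: K2CO3, DMF, 70 °C
Reagents that add atoms: none
Why: Base-induced loss of HCl from trichloroethylene gives dichloroacetylene, to which the phenoxide adds in anti fashion (the established route from phenols to aryl 1,2-dichlorovinyl ethers), so the crowded ring B oxygen only has to add to a linear two-carbon electrophile.

Step 10
Reactants: 17 heptamer (E)-1,2-dichlorovinyl ether; 18 methyl chloroformate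
Product: 21 heptamer propiolate (methyl 3-aryloxypropiolate; aryl = rings B to H bonded through the oxygen on position 1 of ring B), via chloroethynyl ether 19 (not isolated), via lithium acetylide 20 (not isolated)
Conditions: n-BuLi (2.3 equiv), THF, −78 to −40 °C; then 18, −78 to 0 °C
Reagents that add atoms: none
Why: Dehydrochlorination and chlorine–lithium exchange with n-BuLi, the standard conversion of 1,2-dichlorovinyl ethers into lithium alkynyl ethers, followed by C-acylation of the acetylide with the chloroformate should give the ynoate, since 17 holds no carbonyl group or aryl halide and ring metalation of methoxyarenes is slow at −78 °C.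

Step 11
Reactants: 22 1,1-dimethoxyethene; 23 acetyl chloride
Product: 24 4,4-dimethoxybut-3-en-2-one
Conditions: Et3N, Et2O, 0 °C to rt
Reagents that add atoms: none
Why: C-acylation of the nucleophilic ketene acetal by the acid chloride, followed by loss of HCl to the amine, is the usual preparation of this vinylogous ester.

Step 12
Reactants: 24 4,4-dimethoxybut-3-en-2-one
Product: 26 1,1-dimethoxy-3-(trimethylsilyloxy)buta-1,3-diene, via lithium enolate 25 (not isolated)
Conditions: LiN(iPr)2, THF, −78 °C; then Me3SiCl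
Reagents that add atoms: chlorotrimethylsilane, C[Si](C)(C)Cl
Why: Kinetic deprotonation at the methyl ketone, the only enolisable position, and O-silylation of the lithium enolate (silyl enol ether formation) should give the 2-silyloxy diene.

Step 13
Reactants: 21 heptamer propiolate; 26 1,1-dimethoxy-3-(trimethylsilyloxy)buta-1,3-diene
Product: 29 octamer benzoate (methyl 2-aryloxy-4-hydroxy-6-methoxybenzoate; rings A to H), via cycloadduct 27 (not isolated), via silyl ether 28 (not isolated)
Conditions: toluene, 100 °C, sealed tube, argon, 26 in excess; then 1 M HCl, THF, rt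
Reagents that add atoms: none
Why: A normal-demand Diels–Alder addition is expected in which the CH2 terminus of diene 26, its most nucleophilic carbon, attacks the aryloxy-bearing alkyne carbon of 21 (the bond between positions 1 and 6 of ring A) and the ketene acetal carbon then closes onto the ester-bearing carbon (the bond between positions 2 and 3), most likely asynchronously. The closest known reaction type is the cycloaddition of 1,1-dialkoxy-3-silyloxybuta-1,3-dienes with alkynoates, which leads to resorcinol monoalkyl ethers after loss of alcohol. Ring A closes as a six-membered carbocycle in a [4+2] mode to cyclohexa-1,4-diene 27, which aromatises by 1,4-elimination of methanol to silyl ether 28, and dilute acid then frees the hydroxyl on position 5. No stereocentre is created, because the two sp3 carbons of 27 become aromatic. The step needs regioselectivity, and the ester secures it by making the oxygen-bearing alkyne carbon the electrophilic terminus, so that the ether oxygen ends meta to both new ring oxygens and the ester sits on position 2 between two oxygens, from where it can be removed. The crowded ring B oxygen is thereby arylated without attacking an aromatic carbon, and rings B to H are ether spectators under the neutral thermal conditions.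

Step 14
Reactants: 29 octamer benzoate
Product: 31 octamer phenol (3-aryloxy-5-methoxyphenol; nonadecamethyl ether of the target), via benzoic acid 30 (not isolated)
Conditions: KOH, H2O/DMSO, 110 °C, argon; then aq. HCl to pH 1, 60 °C
Reagents that add atoms: none
Why: Saponification followed by protodecarboxylation should remove the ester, because a 2,4,6-trioxygenated benzoic acid is protonated at the ipso carbon and loses CO2 readily on acidification, as in the classical conversion of β-resorcylate esters into resorcinols.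

Step 15
Reactants: 31 octamer phenol
Product: 32 CNP0319661.0
Conditions: BBr3 (excess), CH2Cl2, −78 °C to rt, argon; then MeOH, H2O
Reagents that add atoms: none
Why: Lewis acid ether cleavage with BBr3 should remove all nineteen methyl groups by bromide attack on the O-methyl carbons of the boron-complexed ethers, while the diaryl ether bonds, which offer no sp3 carbon, stay intact.

**Compound list**

1 | 5-bromo-1,2,3-trimethoxybenzene | COc1cc(Br)cc(OC)c1OC | starting material
2 | chloro ether: 1-bromo-2-[chloro(methoxy)methyl]-3,4,5-trimethoxybenzene (racemic, not isolated) | COC(Cl)c1c(Br)cc(OC)c(OC)c1OC | intermediate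
3 | 6-bromo-2,3,4-trimethoxybenzaldehyde | O=Cc1c(Br)cc(OC)c(OC)c1OC | intermediate
4 | 4-bromo-2,6-dimethoxyphenol | COc1cc(Br)cc(OC)c1O | starting material
5 | dimer aldehyde: 6-(4-bromo-2,6-dimethoxyphenoxy)-2,3,4-trimethoxybenzaldehyde | O=Cc1c(Oc2c(OC)cc(Br)cc2OC)cc(OC)c(OC)c1OC | intermediate
6 | 2,4,6-trimethoxyphenol | COc1cc(OC)c(O)c(OC)c1 | starting material
7 | trimer aldehyde (rings F, G, H): 6-[2,6-dimethoxy-4-(2,4,6-trimethoxyphenoxy)phenoxy]-2,3,4-trimethoxybenzaldehyde | O=Cc1c(Oc2c(OC)cc(Oc3c(OC)cc(OC)cc3OC)cc2OC)cc(OC)c(OC)c1OC | intermediate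
8 | trimer formate: formate ester of phenol 9 (not isolated) | O=COc1c(Oc2c(OC)cc(Oc3c(OC)cc(OC)cc3OC)cc2OC)cc(OC)c(OC)c1OC | intermediate
9 | trimer phenol: 6-[2,6-dimethoxy-4-(2,4,6-trimethoxyphenoxy)phenoxy]-2,3,4-trimethoxyphenol | Oc1c(Oc2c(OC)cc(Oc3c(OC)cc(OC)cc3OC)cc2OC)cc(OC)c(OC)c1OC | intermediate
10 | pentamer aldehyde (rings D to H): 2,3,4-trimethoxybenzaldehyde bearing at position 6 a 2,6-dimethoxyphenoxy group (ring E) whose position 4 carries the phenol oxygen of 9 | O=Cc1c(Oc2c(OC)cc(Oc3c(Oc4c(OC)cc(Oc5c(OC)cc(OC)cc5OC)cc4OC)cc(OC)c(OC)c3OC)cc2OC)cc(OC)c(OC)c1OC | intermediate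
11 | pentamer formate: formate ester of phenol 12 (not isolated) | O=COc1c(Oc2c(OC)cc(Oc3c(Oc4c(OC)cc(Oc5c(OC)cc(OC)cc5OC)cc4OC)cc(OC)c(OC)c3OC)cc2OC)cc(OC)c(OC)c1OC | intermediate
12 | pentamer phenol: 10 with CHO replaced by OH | Oc1c(Oc2c(OC)cc(Oc3c(Oc4c(OC)cc(Oc5c(OC)cc(OC)cc5OC)cc4OC)cc(OC)c(OC)c3OC)cc2OC)cc(OC)c(OC)c1OC | intermediate
13 | heptamer aldehyde (rings B to H): 2,3,4-trimethoxybenzaldehyde bearing at position 6 a 2,6-dimethoxyphenoxy group (ring C) whose position 4 carries the phenol oxygen of 12 | O=Cc1c(Oc2c(OC)cc(Oc3c(Oc4c(OC)cc(Oc5c(Oc6c(OC)cc(Oc7c(OC)cc(OC)cc7OC)cc6OC)cc(OC)c(OC)c5OC)cc4OC)cc(OC)c(OC)c3OC)cc2OC)cc(OC)c(OC)c1OC | intermediate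
14 | heptamer formate: formate ester of phenol 15 (not isolated) | O=COc1c(Oc2c(OC)cc(Oc3c(Oc4c(OC)cc(Oc5c(Oc6c(OC)cc(Oc7c(OC)cc(OC)cc7OC)cc6OC)cc(OC)c(OC)c5OC)cc4OC)cc(OC)c(OC)c3OC)cc2OC)cc(OC)c(OC)c1OC | intermediate
15 | heptamer phenol: 13 with CHO replaced by OH (ring B carries the free hydroxyl on position 1, the aryloxy group on position 2 and methoxy groups on positions 4 to 6) | Oc1c(Oc2c(OC)cc(Oc3c(Oc4c(OC)cc(Oc5c(Oc6c(OC)cc(Oc7c(OC)cc(OC)cc7OC)cc6OC)cc(OC)c(OC)c5OC)cc4OC)cc(OC)c(OC)c3OC)cc2OC)cc(OC)c(OC)c1OC | intermediate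
16 | trichloroethylene | ClC=C(Cl)Cl | starting material
17 | heptamer (E)-1,2-dichlorovinyl ether: (E)-1,2-dichlorovinyl ether of phenol 15 | Cl/C=C(/Cl)Oc1c(Oc2c(OC)cc(Oc3c(Oc4c(OC)cc(Oc5c(Oc6c(OC)cc(Oc7c(OC)cc(OC)cc7OC)cc6OC)cc(OC)c(OC)c5OC)cc4OC)cc(OC)c(OC)c3OC)cc2OC)cc(OC)c(OC)c1OC | intermediate
18 | methyl chloroformate | COC(=O)Cl | starting material
19 | chloroethynyl ether of phenol 15 (not isolated) | ClC#COc1c(Oc2c(OC)cc(Oc3c(Oc4c(OC)cc(Oc5c(Oc6c(OC)cc(Oc7c(OC)cc(OC)cc7OC)cc6OC)cc(OC)c(OC)c5OC)cc4OC)cc(OC)c(OC)c3OC)cc2OC)cc(OC)c(OC)c1OC | intermediate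
20 | lithium acetylide: lithium 2-aryloxyethynide derived from 15 (not isolated) | [Li]C#COc1c(Oc2c(OC)cc(Oc3c(Oc4c(OC)cc(Oc5c(Oc6c(OC)cc(Oc7c(OC)cc(OC)cc7OC)cc6OC)cc(OC)c(OC)c5OC)cc4OC)cc(OC)c(OC)c3OC)cc2OC)cc(OC)c(OC)c1OC | intermediate
21 | heptamer propiolate: methyl 3-aryloxypropiolate, aryl = 15 less its hydroxyl hydrogen | COC(=O)C#COc1c(Oc2c(OC)cc(Oc3c(Oc4c(OC)cc(Oc5c(Oc6c(OC)cc(Oc7c(OC)cc(OC)cc7OC)cc6OC)cc(OC)c(OC)c5OC)cc4OC)cc(OC)c(OC)c3OC)cc2OC)cc(OC)c(OC)c1OC | intermediate
22 | 1,1-dimethoxyethene | C=C(OC)OC | starting material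
23 | acetyl chloride | CC(=O)Cl | starting material
24 | 4,4-dimethoxybut-3-en-2-one | CC(=O)C=C(OC)OC | intermediate
25 | lithium enolate: lithium 4,4-dimethoxybuta-1,3-dien-2-olate (not isolated) | [Li]OC(=C)C=C(OC)OC | intermediate
26 | 1,1-dimethoxy-3-(trimethylsilyloxy)buta-1,3-diene | COC(OC)=CC(=C)O[Si](C)(C)C | intermediate
27 | cycloadduct: methyl 2-aryloxy-6,6-dimethoxy-4-(trimethylsilyloxy)cyclohexa-1,4-diene-1-carboxylate (not isolated) | COC(=O)C1=C(Oc2c(Oc3c(OC)cc(Oc4c(Oc5c(OC)cc(Oc6c(Oc7c(OC)cc(Oc8c(OC)cc(OC)cc8OC)cc7OC)cc(OC)c(OC)c6OC)cc5OC)cc(OC)c(OC)c4OC)cc3OC)cc(OC)c(OC)c2OC)CC(O[Si](C)(C)C)=CC1(OC)OC | intermediate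
28 | silyl ether: methyl 2-aryloxy-6-methoxy-4-(trimethylsilyloxy)benzoate (not isolated) | COC(=O)c1c(OC)cc(O[Si](C)(C)C)cc1Oc2c(Oc3c(OC)cc(Oc4c(Oc5c(OC)cc(Oc6c(Oc7c(OC)cc(Oc8c(OC)cc(OC)cc8OC)cc7OC)cc(OC)c(OC)c6OC)cc5OC)cc(OC)c(OC)c4OC)cc3OC)cc(OC)c(OC)c2OC | intermediate
29 | octamer benzoate: methyl 2-aryloxy-4-hydroxy-6-methoxybenzoate (rings A to H; in the ring A numbering the ester sits on position 2, the methoxy group on position 3 and the hydroxyl on position 5) | COC(=O)c1c(OC)cc(O)cc1Oc2c(Oc3c(OC)cc(Oc4c(Oc5c(OC)cc(Oc6c(Oc7c(OC)cc(Oc8c(OC)cc(OC)cc8OC)cc7OC)cc(OC)c(OC)c6OC)cc5OC)cc(OC)c(OC)c4OC)cc3OC)cc(OC)c(OC)c2OC | intermediate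
30 | benzoic acid: 2-aryloxy-4-hydroxy-6-methoxybenzoic acid (not isolated) | OC(=O)c1c(OC)cc(O)cc1Oc2c(Oc3c(OC)cc(Oc4c(Oc5c(OC)cc(Oc6c(Oc7c(OC)cc(Oc8c(OC)cc(OC)cc8OC)cc7OC)cc(OC)c(OC)c6OC)cc5OC)cc(OC)c(OC)c4OC)cc3OC)cc(OC)c(OC)c2OC | intermediate
31 | octamer phenol: 3-aryloxy-5-methoxyphenol, the nonadecamethyl ether of the target | COc1cc(O)cc(Oc2c(Oc3c(OC)cc(Oc4c(Oc5c(OC)cc(Oc6c(Oc7c(OC)cc(Oc8c(OC)cc(OC)cc8OC)cc7OC)cc(OC)c(OC)c6OC)cc5OC)cc(OC)c(OC)c4OC)cc3OC)cc(OC)c(OC)c2OC)c1 | intermediate
32 | CNP0319661.0 (octameric aryl ether with twenty free hydroxyls) | Oc1cc(O)cc(Oc2c(Oc3c(O)cc(Oc4c(Oc5c(O)cc(Oc6c(Oc7c(O)cc(Oc8c(O)cc(O)cc8O)cc7O)cc(O)c(O)c6O)cc5O)cc(O)c(O)c4O)cc3O)cc(O)c(O)c2O)c1 | target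

**Step count**

Total step count: 15.
Longest linear sequence: 13 steps (steps 1 to 10 and 13 to 15, from compound 1). The diene branch adds steps 11 and 12.

**Steps most likely to fail**

1. Step 13. The aryloxy group donates into the alkyne and lowers its dienophilicity. Decay of the diene, [2+2] addition across the ketene acetal double bond or hydration of the ynoate may therefore outrun the cycloaddition. Fallback: setting out from heptamer phenol 15 (which also bypasses steps 9 and 10), Ullmann coupling with commercial 1-bromo-3,5-dimethoxybenzene (CuI, picolinic acid, K3PO4, DMSO, 100 °C) would arylate the ring B oxygen in the same polarity as steps 3, 5 and 7. This would give the icosamethyl ether of the target F1. BBr3 in CH2Cl2, as in step 15, would then cleave all twenty methyl ethers, and the fallback comes back to the route at target 32.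

2. Step 2. Chemoselectivity may be lost: insertion of copper into the carbon–bromine bond of bromophenol 4 or of product 5 would lead to oligomeric aryl ethers. Fallback: the chain is grown one ring at a time from two mono-bromo aldehydes, so that no phenol ever carries a bromide; compounds 4 and 5 are then not needed.
   - Setting out from phenol 6, Ullmann coupling (CuI, picolinic acid, K3PO4, DMSO) with commercial 4-bromo-2,6-dimethoxybenzaldehyde would give 2,6-dimethoxy-4-(2,4,6-trimethoxyphenoxy)benzaldehyde F2.
   - Baeyer–Villiger oxidation with mCPBA would give 2,6-dimethoxy-4-(2,4,6-trimethoxyphenoxy)phenyl formate F3, methanolysed without isolation to 2,6-dimethoxy-4-(2,4,6-trimethoxyphenoxy)phenol F4.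
   - Ullmann coupling of this phenol with bromo aldehyde 3 would give trimer aldehyde 7, which step 4 turns into trimer phenol 9.
   - The same operations are then repeated. Phenol 9 and 4-bromo-2,6-dimethoxybenzaldehyde would give tetramer aldehyde F5, oxidised to tetramer formate F6 and methanolysed to tetramer phenol F7, which couples with 3 to pentamer aldehyde 10.
   - Step 6 gives pentamer phenol 12, which with 4-bromo-2,6-dimethoxybenzaldehyde would give hexamer aldehyde F8, oxidised to hexamer formate F9 and methanolysed to hexamer phenol F10.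
   - Coupling of this phenol with 3 would give heptamer aldehyde 13, where the fallback comes back to the route for good.

3. Step 15. Ether cleavage may stop short on the crowded trioxygenated rings, and the free icosaphenol may oxidise in air during isolation. Fallback: setting out from 31, the BBr3 treatment is followed, after a methanol quench and evaporation, by acetylation of the crude polyphenol in the same flask (Ac2O, pyridine). This would give the icosaacetate of the target F11, which is stable to air and can be chromatographed on silica, with incompletely demethylated material separated and resubmitted. Acid-catalysed transesterification (HCl from AcCl in MeOH, rt, argon) would then release 32 under non-oxidising conditions.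

Further compounds
F1 | step 13 | icosamethyl ether of the target (3,5-dimethoxyphenyl ether of phenol 15) | COc1cc(OC)cc(Oc2c(Oc3c(OC)cc(Oc4c(Oc5c(OC)cc(Oc6c(Oc7c(OC)cc(Oc8c(OC)cc(OC)cc8OC)cc7OC)cc(OC)c(OC)c6OC)cc5OC)cc(OC)c(OC)c4OC)cc3OC)cc(OC)c(OC)c2OC)c1
F2 | step 2 | 2,6-dimethoxy-4-(2,4,6-trimethoxyphenoxy)benzaldehyde | O=Cc1c(OC)cc(Oc2c(OC)cc(OC)cc2OC)cc1OC
F3 | step 2 | 2,6-dimethoxy-4-(2,4,6-trimethoxyphenoxy)phenyl formate | O=COc1c(OC)cc(Oc2c(OC)cc(OC)cc2OC)cc1OC
F4 | step 2 | 2,6-dimethoxy-4-(2,4,6-trimethoxyphenoxy)phenol | Oc1c(OC)cc(Oc2c(OC)cc(OC)cc2OC)cc1OC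
F5 | step 2 | tetramer aldehyde (rings E to H): 2,6-dimethoxybenzaldehyde whose position 4 carries the phenol oxygen of 9 | O=Cc1c(OC)cc(Oc2c(Oc3c(OC)cc(Oc4c(OC)cc(OC)cc4OC)cc3OC)cc(OC)c(OC)c2OC)cc1OC
F6 | step 2 | tetramer formate: formate ester of phenol F7 | O=COc1c(OC)cc(Oc2c(Oc3c(OC)cc(Oc4c(OC)cc(OC)cc4OC)cc3OC)cc(OC)c(OC)c2OC)cc1OC
F7 | step 2 | tetramer phenol: F5 with CHO replaced by OH | Oc1c(OC)cc(Oc2c(Oc3c(OC)cc(Oc4c(OC)cc(OC)cc4OC)cc3OC)cc(OC)c(OC)c2OC)cc1OC
F8 | step 2 | hexamer aldehyde (rings C to H): 2,6-dimethoxybenzaldehyde whose position 4 carries the phenol oxygen of 12 | O=Cc1c(OC)cc(Oc2c(Oc3c(OC)cc(Oc4c(Oc5c(OC)cc(Oc6c(OC)cc(OC)cc6OC)cc5OC)cc(OC)c(OC)c4OC)cc3OC)cc(OC)c(OC)c2OC)cc1OC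
F9 | step 2 | hexamer formate: formate ester of phenol F10 | O=COc1c(OC)cc(Oc2c(Oc3c(OC)cc(Oc4c(Oc5c(OC)cc(Oc6c(OC)cc(OC)cc6OC)cc5OC)cc(OC)c(OC)c4OC)cc3OC)cc(OC)c(OC)c2OC)cc1OC
F10 | step 2 | hexamer phenol: F8 with CHO replaced by OH | Oc1c(OC)cc(Oc2c(Oc3c(OC)cc(Oc4c(Oc5c(OC)cc(Oc6c(OC)cc(OC)cc6OC)cc5OC)cc(OC)c(OC)c4OC)cc3OC)cc(OC)c(OC)c2OC)cc1OC
F11 | step 15 | icosaacetate of the target | CC(=O)Oc1cc(OC(C)=O)cc(Oc2c(Oc3c(OC(C)=O)cc(Oc4c(Oc5c(OC(C)=O)cc(Oc6c(Oc7c(OC(C)=O)cc(Oc8c(OC(C)=O)cc(OC(C)=O)cc8OC(C)=O)cc7OC(C)=O)cc(OC(C)=O)c(OC(C)=O)c6OC(C)=O)cc5OC(C)=O)cc(OC(C)=O)c(OC(C)=O)c4OC(C)=O)cc3OC(C)=O)cc(OC(C)=O)c(OC(C)=O)c2OC(C)=O)c1
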